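I started from the constants, with the charge and the questions beside them.

    dissolved substrate + partner → target (k1 = 0.042 M⁻¹ s⁻¹)
    dissolved substrate + target → side product (k2 = 1.4 M⁻¹ s⁻¹)
    partner → decomposed reagent (k3 = 0.0012 s⁻¹)
    2 solid substrate → homo dimer (k4 = 0.0073 M⁻¹ s⁻¹)
    solid substrate ⇌ dissolved substrate, rate k5*(cs5 - [dissolved substrate]) while solid is left; crystals form when [dissolved substrate] > cs5 (cs5 = 31 mM, k5 = 0.0017 s⁻¹)

solid substrate 0.050 M; partner 4.00 equiv; time 5.0 min

* the target standing at 5.0 min, as a percentage of the solid substrate charged
* concentration of dissolved substrate in solution at 5.0 min, in percent of saturation

- percent here means solid substrate units held: one side product or homo dimer counts as two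
- for a step with 2 of a species take k times the square, and two of it per event
- solid substrate is a solid; its amount is given per volume of the solution
- at the start none of the solid substrate is in solution
- dissolved substrate means what is dissolved; the solid is not counted in it
- run time (flask): 5.0 min

I reckoned in rates. Dissolved substrate has two exits, so call the constants ka = 0.042 M⁻¹ s⁻¹ for partner and kb = 1.4 M⁻¹ s⁻¹ for target. Per dissolved substrate, target then gains at ka[partner] − kb[target], with brackets for concentrations. At the start that gain was 0.504 min⁻¹, a half-life of 1.4 min for dissolved substrate by the partner step with partner as charged, shorter than the run.

I counted two things that slowed the gain. Partner decays with a half-life of 9.6 min, which by the end of the run multiplies ka[partner] by 0.698. Target also slows itself, and the gain vanishes at C = (ka/kb)[partner], the break-even target, with ka/kb serving as the selectivity factor. As charged, C was 12.0% of the solid substrate. With that decay I put it at 8.37% for the end. Dissolving into a solution kept empty could deliver up to 31.6% by then, more than that, so I committed to a target somewhat under 8.37%. I had no figure for saturation.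

The forecast gave target 6.9% (6% to 7.8%) and saturation 13.5% (11.5% to 15.5%), on the ground that “its fast reaction with dissolved substrate nearly cancels its formation by 5 min”. Its target lay below my figure.

The flask gave target 6.90% and saturation 13.8%, both inside the forecast's ranges.

With partner at 67% of its charge at 5.00 min, C in this flask stood at 8.03%, and target was made 1.16 times as fast as it was used. Striking out the passing of dissolved substrate + target into side product raised target from 6.90% to 15.6%, the largest single effect tried but not a whole explanation. Read at 12 min, the same flask had partner at 37.2%, so C was 4.46%, below its target, which had fallen from 6.25% at 10.0 min to 5.40%.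

The rate constants are assumed; the rest is arithmetic.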